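I will take the ratio of target to other capture product, the selectivity of the capture, from its two ends and join them, counting everything as fractions of the charge.

| flask | substrate | second nucleophile | solid first nucleophile | remark | time |
|---|---|---|---|---|---|
| elm | 20 mM | 50 mM | 28 mM | run made earlier |  |
| birch | 20 mM | 50 mM | 44 mM | run made earlier |  |
| flask | 20 mM | 50.0 mM | 20.0 mM |  | 15 d |

- elm (time / d: target / %, other capture product / %, substrate / %): 2.50: 10.4, 74.1, 16.3; 5.00: 13.5, 83.4, 3.0; 8.00: 13.1, 85.2, 1.2; 10.0: 13.5, 85.5, 1.4; 12.0: 14.7, 86.0, 2.1; 15.0: 13.3, 85.7, 0; 20.0: 14.0, 85.0, 0
- birch (time / d: target / %, other capture product / %, substrate / %): 1.25: 7.8, 53.2, 41.0; 2.00: 7.9, 69.6, 25.0; 3.00: 11.2, 77.3, 11.4; 5.00: 14.0, 82.4, 3.1; 8.00: 14.1, 84.4, 0; 12.0: 15.2, 84.1, 0; 20.0: 13.3, 86.0, 0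

(scatter of a reading: 1 percentage point)

- given per volume of solution although it is solid: solid first nucleophile
- steps thought possible: second nucleophile <-> dormant form; first nucleophile + intermediate -> target; substrate -> intermediate; second nucleophile + intermediate -> other capture product; solid first nucleophile <-> first nucleophile
- at the start none of the solid first nucleophile is in solution

1. ratio of target to other capture product at 50 min
2. ratio of target to other capture product at 15 d

What is the late end? Elm at 20.0 d reads 0.165 and birch reads 0.155, so in these two readings, with their scatter, more solid charged did not raise the ratio, and I commit to their mean, 0.160.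

But this flask has less solid than either run. Target at elm's level would take 14.0% of this flask's solid, so I keep the ratio 0.160 for this flask unless the solubility lies above this charge.

And the early end? None of the solid is in solution at the start, so this is an induction period. I assume that in this early stretch the solid dissolves at a steady rate and the substrate has hardly fallen; then target grows with the square of time and other capture product with time, so their ratio leaves zero along a straight line. Its steepness is the early slope 0.117 d⁻¹, the cumulative ratio gained per day from the start, read at birch's first reading. At 50 min that gives 0.00407.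

Isn't that reading late? Yes: other capture product already stands at 53.2% there, and birch carried more solid than this flask, so I trust the size of the figure and not its second digit.

The forecast gives 0.03 (0.005 to 0.14) and 0.16 (0.125 to 0.175), reasoning “At 50 min little has dissolved, so the cumulative ratio should be far lower”. Its early figure is higher than mine.

The flask gives 0.00302 at 50 min and 0.167 at 15 d, with first nucleophile at 1.41 mM after 1.50 d and 3.30 mM after 15.0 d.

    second nucleophile ⇌ dormant form (K = 0.740, k = 3.00 × 10⁻⁵ s⁻¹)
    first nucleophile + intermediate → target (k = 0.280 M⁻¹ s⁻¹)
    substrate → intermediate (k = 8.30 × 10⁻⁶ s⁻¹)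
    second nucleophile + intermediate → other capture product (k = 0.0860 M⁻¹ s⁻¹)
    solid first nucleophile ⇌ first nucleophile, rate k5*(cs5 - [first nucleophile]) while solid is left; crystals form when [first nucleophile] > cs5 (solubility = 3.30 mM, k = 8.40 × 10⁻⁶ s⁻¹)

The early slope's 0.00407 stands 1.35 times above the flask's value. For the neighbour charged with 30 mM of second nucleophile, the slope scaled inversely with that charge gives 0.00679 at 50 min, and that neighbour stands at 0.00520.

The readings come from a simulation with constants of no real substance, noise included.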